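**Plan**

1. Retrosynthesis: the C7 silyl ether comes off last; then both bonds to the ring B carbonyl carbon are cut, C6(ring B)–C(=O) and C(=O)–CH2, and that carbon is traced back to carbon monoxide.
2. Enabling feature: this carbonyl sits on C6 of the 7-hydroxychromene (ring B), para to the pyran oxygen O1 and ortho to the C7 hydroxyl, a position that can carry iodine; its other neighbour is a CH2 that is the methyl group of the 6-acetylchromene (ring A).
3. Forward: the ring B pyran is closed first (4-iodoresorcinol plus 3-methylbut-2-enal, condensation then oxa-6π closure), and the ring A pyran separately (propargyl ether Claisen cascade on 4-hydroxyacetophenone).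
4. The 1,3-dicarbonyl chain is then assembled from aryl iodide, CO and methyl ketone in one palladium-catalysed operation, and desilylation ends the route.
5. Stereochemistry: the target has no stereocentre and both ring alkenes are cis by ring constraint, so nothing needs to be controlled.

Key step: step 6

Remark: the protected and the free 1,3-diketone are drawn as diketo tautomers; both are expected to exist largely as hydrogen-bonded enols, which does not change the route.

**Route**

Step 1
Reactants: 1 resorcinol (benzene-1,3-diol)
Product: 2 4-iodoresorcinol (4-iodobenzene-1,3-diol)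
Conditions: ICl (1.0 equiv), Et2O, 0 °C to rt
Reagents that add atoms: iodine monochloride, ClI
Why: Electrophilic aromatic iodination with one equivalent of ICl in ether should go to C4, the open carbon ortho to one hydroxyl and para to the other, in preference to the flanked C2, and the iodine introduced slows a second substitution.

Step 2
Reactants: 2 4-iodoresorcinol; 3 3-methylbut-2-enal
Product: 5 6-iodo-2,2-dimethyl-2H-chromen-7-ol, via ortho-quinone methide 4 (not isolated)
Conditions: 3 (1.5 equiv), ethylenediammonium diacetate (20 mol%), xylene, reflux (Dean–Stark)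
Reagents that add atoms: none
Why: Amine-catalysed Knoevenagel-type condensation of the enal (as its iminium ion) at C6 of 2, the unhindered carbon para to the more acidic C3 hydroxyl, followed by loss of water should give ortho-quinone methide 4, whose oxa-6π electrocyclisation onto the only adjacent oxygen closes the pyran and places iodine at C6 and the free hydroxyl at C7.

Step 3
Reactants: 5 6-iodo-2,2-dimethyl-2H-chromen-7-ol
Product: 6 tert-butyl[(6-iodo-2,2-dimethyl-2H-chromen-7-yl)oxy]dimethylsilane
Conditions: TBSCl, imidazole, DMF, rt
Reagents that add atoms: tert-butyldimethylsilyl chloride, CC(C)(C)[Si](C)(C)Cl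
Why: Imidazole-promoted silylation of a phenol is routine, leaves the aryl iodide and the chromene alkene untouched, and masks the only acidic OH before the carbonylation.

Step 4
Reactants: 7 4-hydroxyacetophenone; 8 3-chloro-3-methylbut-1-yne
Product: 9 1-{4-[(2-methylbut-3-yn-2-yl)oxy]phenyl}ethan-1-one
Conditions: 8 (1.5 equiv), CuCl2·2H2O (1 mol%), DBU, MeCN, 0 °C to rt
Reagents that add atoms: none
Why: Copper-catalysed O-propargylation of a phenol with a tertiary propargylic chloride proceeds through a copper acetylide-derived electrophile and therefore tolerates both the hindered tertiary centre and the weakly nucleophilic para-acetylphenoxide.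

Step 5
Reactants: 9 1-{4-[(2-methylbut-3-yn-2-yl)oxy]phenyl}ethan-1-one
Product: 12 1-(2,2-dimethyl-2H-chromen-6-yl)ethan-1-one, via allenylphenol 10 (not isolated), via ortho-quinone methide 11 (not isolated)
Conditions: PhNEt2, 190 °C
Reagents that add atoms: none
Why: Thermal aryl propargyl ether Claisen rearrangement and enolisation should give allenylphenol 10, a 1,5-hydrogen shift then gives ortho-quinone methide 11 and oxa-6π electrocyclisation closes the 2,2-dimethylpyran; because the two ortho positions of 9 are equivalent, a single chromene with the acetyl group at C6 (para to O1) is expected.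

Step 6
Reactants: 6 tert-butyl[(6-iodo-2,2-dimethyl-2H-chromen-7-yl)oxy]dimethylsilane; 12 1-(2,2-dimethyl-2H-chromen-6-yl)ethan-1-one; 13 carbon monoxide
Product: 17 glyinflanin D tert-butyldimethylsilyl ether, via aroylpalladium iodide complex 14 (not isolated), via chloromagnesium enolate 15 (not isolated), via chloromagnesium diketonate 16 (not isolated)
Conditions: 12 (1.5 equiv), Pd(dba)2 (5 mol%), 1,3-bis(diphenylphosphino)propane (dppp, 5 mol%), CO (1 atm, sealed two-chamber vessel), MgCl2 (2 equiv), Et3N (4 equiv), 1,4-dioxane, 80 °C; then cold 1 M aq. HCl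
Reagents that add atoms: none
Why: Oxidative addition of the C6–I bond of 6 to the zerovalent palladium–dppp complex and migratory insertion of CO should give aroylpalladium iodide complex 14 (divalent palladium), while MgCl2 and Et3N convert methyl ketone 12 by soft enolisation into chloromagnesium enolate 15. Enolate 15 displaces iodide on palladium and C–C reductive elimination forms the C(=O)–CH2 bond and returns zerovalent palladium, so the C6–C(=O) and C(=O)–CH2 bonds arise in one catalytic cycle; the closest known reaction type is the palladium-catalysed carbonylative α-arylation of aryl methyl ketones with aryl iodides to 1,3-diketones. No ring is closed and no stereocentre is formed. CO insertion must precede enolate capture (otherwise direct α-arylation), which the electron-rich ortho-substituted aryl group, the chelating bisphosphine and the CO atmosphere should secure, and acylation must occur at carbon and not at oxygen, which the covalent magnesium enolate favours. A second acylation is blocked because the more acidic product is held as chloromagnesium diketonate 16 until the acidic work-up. The silyl ether stops a phenoxide from intercepting 14 as an aryl ester, the methyl group of 12 is the only enolisable position, and the cis-disubstituted chromene alkenes next to the quaternary C2 are too hindered for Heck-type insertion.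

Step 7
Reactants: 17 glyinflanin D tert-butyldimethylsilyl ether
Product: 18 glyinflanin D
Conditions: Bu4NF, AcOH (1:1), THF, 0 °C
Reagents that add atoms: none
Why: Fluoride-mediated cleavage of an aryl silyl ether is fast at 0 °C, and the acetic acid buffer keeps the medium near neutral so that the ortho-hydroxy 1,3-diketone should suffer neither retro-Claisen cleavage nor cyclodehydration to a chromone.

**Compound list**

1 | resorcinol (benzene-1,3-diol) | Oc1cccc(O)c1 | starting material
2 | 4-iodoresorcinol (4-iodobenzene-1,3-diol) | Oc1ccc(I)c(O)c1 | intermediate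
3 | 3-methylbut-2-enal | CC(C)=CC=O | starting material
4 | 3-hydroxy-4-iodo-6-(3-methylbut-2-en-1-ylidene)cyclohexa-2,4-dien-1-one (ortho-quinone methide) | O=C1C=C(O)C(I)=CC1=CC=C(C)C | intermediate
5 | 6-iodo-2,2-dimethyl-2H-chromen-7-ol | CC1(C)C=Cc2cc(I)c(O)cc2O1 | intermediate
6 | tert-butyl[(6-iodo-2,2-dimethyl-2H-chromen-7-yl)oxy]dimethylsilane | CC1(C)C=Cc2cc(I)c(O[Si](C)(C)C(C)(C)C)cc2O1 | intermediate
7 | 4-hydroxyacetophenone | CC(=O)c1ccc(O)cc1 | starting material
8 | 3-chloro-3-methylbut-1-yne | CC(C)(Cl)C#C | starting material
9 | 1-{4-[(2-methylbut-3-yn-2-yl)oxy]phenyl}ethan-1-one | CC(=O)c1ccc(OC(C)(C)C#C)cc1 | intermediate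
10 | 1-[4-hydroxy-3-(3-methylbuta-1,2-dien-1-yl)phenyl]ethan-1-one (allenylphenol) | CC(=O)c1ccc(O)c(C=C=C(C)C)c1 | intermediate
11 | 4-acetyl-6-(3-methylbut-2-en-1-ylidene)cyclohexa-2,4-dien-1-one (ortho-quinone methide) | CC(=O)C1=CC(=CC=C(C)C)C(=O)C=C1 | intermediate
12 | 1-(2,2-dimethyl-2H-chromen-6-yl)ethan-1-one | CC(=O)c1ccc2OC(C)(C)C=Cc2c1 | intermediate
13 | carbon monoxide | [C-]#[O+] | starting material
14 | {7-[(tert-butyldimethylsilyl)oxy]-2,2-dimethyl-2H-chromene-6-carbonyl}(iodo)[1,3-bis(diphenylphosphino)propane]palladium (divalent palladium) | CC1(C)C=Cc2cc(C(=O)[Pd-2]3(I)[P+](c4ccccc4)(c4ccccc4)CCC[P+]3(c3ccccc3)c3ccccc3)c(O[Si](C)(C)C(C)(C)C)cc2O1 | intermediate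
15 | chloromagnesium 1-(2,2-dimethyl-2H-chromen-6-yl)ethen-1-olate | C=C(O[Mg]Cl)c1ccc2OC(C)(C)C=Cc2c1 | intermediate
16 | chloromagnesium enolate (chelate) of diketone 17 | CC1(C)C=Cc2cc(C(=O)C=C(O[Mg]Cl)c3cc4c(cc3O[Si](C)(C)C(C)(C)C)OC(C)(C)C=C4)ccc2O1 | intermediate
17 | glyinflanin D tert-butyldimethylsilyl ether, 1-{7-[(tert-butyldimethylsilyl)oxy]-2,2-dimethyl-2H-chromen-6-yl}-3-(2,2-dimethyl-2H-chromen-6-yl)propane-1,3-dione | CC1(C)C=Cc2cc(C(=O)CC(=O)c3cc4c(cc3O[Si](C)(C)C(C)(C)C)OC(C)(C)C=C4)ccc2O1 | intermediate
18 | glyinflanin D, 1-(7-hydroxy-2,2-dimethyl-2H-chromen-6-yl)-3-(2,2-dimethyl-2H-chromen-6-yl)propane-1,3-dione | CC1(C)C=Cc2cc(C(=O)CC(=O)c3cc4c(cc3O)OC(C)(C)C=C4)ccc2O1 | target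

**Step count**

Total: 7 steps. Longest linear sequence: 5 steps (steps 1, 2, 3, 6, 7); the ring A branch (steps 4 and 5) joins at step 6.

**Steps most likely to fail**

Step 6. Direct α-arylation may outrun CO insertion, oxidative addition at the hindered, electron-rich C–I bond may be slow, or the silyl group may be lost under MgCl2/Et3N at 80 °C so that the freed phenoxide is aroylated at oxygen. The fallback sets out from 6 and 12 and comes back at 17, building the chain stepwise at the alcohol oxidation level. Iodine–magnesium exchange on 6 with iPrMgCl·LiCl in THF at −20 °C gives {7-[(tert-butyldimethylsilyl)oxy]-2,2-dimethyl-2H-chromen-6-yl}magnesium chloride F1, which is formylated with DMF to 7-[(tert-butyldimethylsilyl)oxy]-2,2-dimethyl-2H-chromene-6-carbaldehyde F2. Ketone 12 is deprotonated with lithium diisopropylamide in THF at −78 °C to lithium 1-(2,2-dimethyl-2H-chromen-6-yl)ethen-1-olate F3, and aldol addition to F2 gives the racemic β-hydroxy ketone 3-{7-[(tert-butyldimethylsilyl)oxy]-2,2-dimethyl-2H-chromen-6-yl}-1-(2,2-dimethyl-2H-chromen-6-yl)-3-hydroxypropan-1-one F4. Oxidation with Dess–Martin periodinane in CH2Cl2 removes the transient stereocentre and should deliver 17.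

Step 2. C–C bond formation may occur at the flanked C2 of 2 instead of C6 (leading to 5-hydroxychromene regioisomers), a second annulation may take place at C8 of the product, or the iodophenol may degrade on prolonged heating. The fallback sets out from 1 and 3, makes step 1 unnecessary and comes back at 5 by reversing the order of events. Resorcinol and 3-methylbut-2-enal are condensed in pyridine at 140 °C to 2,2-dimethyl-2H-chromen-7-ol F5. F5 is then iodinated with N-iodosuccinimide in CH2Cl2 at 0 °C; substitution is expected at C6, the open position ortho to the hydroxyl and para to O1, giving 5.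

Step 4. Elimination of HCl from the tertiary propargylic chloride and slow etherification of the acetyl-deactivated phenoxide may leave the phenol largely unreacted. The fallback sets out from 7 and 3, bypasses steps 4 and 5 and comes back at 12. 4-Hydroxyacetophenone, 3-methylbut-2-enal and PhB(OH)2 are heated with catalytic propionic acid in toluene under Dean–Stark conditions, an ortho-specific condensation that passes through racemic 1-[4-(2-methylprop-1-en-1-yl)-2-phenyl-4H-1,3,2-benzodioxaborinin-6-yl]ethan-1-one F6. On continued heating F6 should fragment to ortho-quinone methide 11, which electrocyclises to 12.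

**Further compounds**

F1 | step 6 | {7-[(tert-butyldimethylsilyl)oxy]-2,2-dimethyl-2H-chromen-6-yl}magnesium chloride | CC1(C)C=Cc2cc([Mg]Cl)c(O[Si](C)(C)C(C)(C)C)cc2O1
F2 | step 6 | 7-[(tert-butyldimethylsilyl)oxy]-2,2-dimethyl-2H-chromene-6-carbaldehyde | CC1(C)C=Cc2cc(C=O)c(O[Si](C)(C)C(C)(C)C)cc2O1
F3 | step 6 | lithium 1-(2,2-dimethyl-2H-chromen-6-yl)ethen-1-olate | [Li]OC(=C)c1ccc2OC(C)(C)C=Cc2c1
F4 | step 6 | racemic 3-{7-[(tert-butyldimethylsilyl)oxy]-2,2-dimethyl-2H-chromen-6-yl}-1-(2,2-dimethyl-2H-chromen-6-yl)-3-hydroxypropan-1-one | CC1(C)C=Cc2cc(C(=O)CC(O)c3cc4c(cc3O[Si](C)(C)C(C)(C)C)OC(C)(C)C=C4)ccc2O1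
F5 | step 2 | 2,2-dimethyl-2H-chromen-7-ol | CC1(C)C=Cc2ccc(O)cc2O1
F6 | step 4 | racemic 1-[4-(2-methylprop-1-en-1-yl)-2-phenyl-4H-1,3,2-benzodioxaborinin-6-yl]ethan-1-one | CC(=O)c1ccc2OB(c3ccccc3)OC(C=C(C)C)c2c1
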